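**Plan**
Numbering: bicyclo[3.2.1]octene with C1 (allyl-bearing bridgehead), C2=C3(OMe), C4 (enone C=O), C5 (bridgehead CH), C6 (aryl), C7 (methyl), C8 (one-carbon bridge, C=O).
Enabling feature: ring C1–C8–C5–C6–C7 is a cyclopentanone whose carbonyl carbon C8 lies across the ring from the C6–C7 bond, and that bond carries aryl and methyl trans. This is the outcome of conrotatory 4π closure of the (E,E)-divinyl ketone C7=C1–C8(=O)–C5=C6.
Cuts, in retrosynthetic order: O–CH3 and C3–O (methoxy enone back to a C4 ketone), C4–C5 (aldol), C1–allyl (enolate alkylation), C6–C7 together with C5–H (silane-intercepted Nazarov), then C1=C7 and C5=C6 (two aldol condensations on a C6 methyl ketone).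
Forward: the acyclic dienone is built linearly (steps 1–5). The five-membered ring closes first (step 6) and the six-membered ring C1–C2–C3–C4–C5–C8 second (step 10). C3/C4 are then raised to the methoxy enone (steps 11–14).
Stereochemistry: C6/C7 are trans from E,E geometry plus conrotation, with the absolute sense from a confined chiral counter-anion. C1 comes from allylation anti to the C7 methyl. C5 comes from the tether, which can bridge only on the ring face where C1 holds it.

Key step: step 6

Assumption: the sense of conrotation induced by a given antipode of the chiral acid cannot be derived on paper. The form used is the one that leads to the C6/C7 configuration of the target.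
Remark: the locants C1–C8 of the target are used for the same atoms in all intermediates. Systematic names carry their own locants, and changes of R/S between related compounds reflect CIP priorities only.

Step 1
Reactants: 1 5-hexyn-1-ol
Product: 2 (hex-5-yn-1-yloxy)triisopropylsilane
Conditions: i-Pr3SiCl, imidazole, CH2Cl2, 0 °C → rt
Reagents that add atoms: triisopropylsilyl chloride, CC(C)[Si](Cl)(C(C)C)C(C)C
Why: Imidazole-promoted silylation of a primary alcohol, with the bulky TIPS ether chosen because it must later outlast hydroxide, amide bases, a silylium-type Lewis acid and methyllithium.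

Step 2
Reactants: 2 (hex-5-yn-1-yloxy)triisopropylsilane
Product: 3 6-(triisopropylsilyloxy)hexan-2-one
Conditions: Ph3PAuNTf2 (1 mol %), H2O, MeOH, rt → 40 °C
Reagents that add atoms: water, O
Why: Cationic monovalent gold catalyses Markovnikov hydration of the terminal alkyne to the methyl ketone under nearly neutral conditions that leave the silyl ether intact.

Step 3
Reactants: 3 6-(triisopropylsilyloxy)hexan-2-one; 4 3,4-dimethoxybenzaldehyde
Product: 5 (E)-1-(3,4-dimethoxyphenyl)-7-(triisopropylsilyloxy)hept-1-en-3-one
Conditions: NaOH (aq), EtOH, rt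
Reagents that add atoms: 3,4-dimethoxybenzaldehyde 4, COc1ccc(C=O)cc1OC
Why: Claisen–Schmidt condensation, in which an alkyl methyl ketone reacts under hydroxide with a non-enolisable aryl aldehyde at its methyl group and E1cB loss of water gives the E-styryl ketone (C5=C6).

Step 4
Reactants: 5 (E)-1-(3,4-dimethoxyphenyl)-7-(triisopropylsilyloxy)hept-1-en-3-one; 6 acetaldehyde
Product: 8 (E)-1-(3,4-dimethoxyphenyl)-4-(1-hydroxyethyl)-7-(triisopropylsilyloxy)hept-1-en-3-one (mixture of diastereomers), via lithium enolate 7 (not isolated)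
Conditions: LiN(i-Pr)2, THF, −78 °C; then MeCHO, −78 °C
Reagents that add atoms: acetaldehyde 6, CC=O; lithium diisopropylamide, [Li+].CC(C)[N-]C(C)C (lithium kept only in 7)
Why: Directed aldol addition in which the α′-methylene (future C1) is the only enolisable position because the other flank of the ketone is vinylic, and both new stereocentres disappear in the next step, so the mixture is carried on.

Step 5
Reactants: 8 (E)-1-(3,4-dimethoxyphenyl)-4-(1-hydroxyethyl)-7-(triisopropylsilyloxy)hept-1-en-3-one
Product: 10 (1E,4E)-1-(3,4-dimethoxyphenyl)-4-[3-(triisopropylsilyloxy)propyl]hexa-1,4-dien-3-one, via secondary mesylate 9 (not isolated)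
Conditions: MsCl, Et3N, CH2Cl2, 0 °C; then DBU, 0 °C → rt
Reagents that add atoms: methanesulfonyl chloride, CS(=O)(=O)Cl (atoms kept only in 9)
Why: Mesylation followed by DBU-induced E1cB elimination should favour the tiglate-like E alkene (methyl trans to the acyl group), because the Z isomer suffers allylic strain between methyl and carbonyl.

Step 6
Reactants: 10 (1E,4E)-1-(3,4-dimethoxyphenyl)-4-[3-(triisopropylsilyloxy)propyl]hexa-1,4-dien-3-one; 11 triethylsilane
Product: 13 triethyl({(3R,4S)-4-(3,4-dimethoxyphenyl)-3-methyl-2-[3-(triisopropylsilyloxy)propyl]cyclopent-1-en-1-yl}oxy)silane (aryl and methyl trans), via silyloxyallyl cation 12 (not isolated)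
Conditions: IDPi (BINOL-derived imidodiphosphorimidate of the enantiomeric series that gives (3R,4S)-13, 3,3′-[3,5-(CF3)2C6H3] groups and N-SO2CF3 as starting point, 5 mol %), Et3SiH (1.5 equiv, added slowly), toluene, −20 °C; then Et3N
Reagents that add atoms: triethylsilane 11, CC[SiH](CC)CC
Why: Proposed new method: the acid, and after the first turnover its Et3Si+ ion pair, binds the carbonyl oxygen of 10 to give a 3-oxypentadienyl cation paired with the chiral anion; this cation ring-closes to the silyloxyallyl cation 12, Et3SiH gives hydride to C5, and the Et3Si+ so released activates the next molecule of 10, so that the silane ends up as C5–H and O–SiEt3 of 13. The closest known reaction types are the Lewis-acid-promoted reductive (silane-interrupted) Nazarov cyclisation, which is racemic and normally ends at the ketone, and the confined-Brønsted-acid-catalysed enantioselective Nazarov cyclisation of simple divinyl ketones, which ends by proton loss; their combination is untested. The five-membered ring C1–C8–C5–C6–C7 closes by a thermally allowed conrotatory 4π electrocyclisation (formally 5-endo-trig) that forms C6–C7. C6 and C7 are set relative to each other by conrotation of the two E termini, which puts aryl and methyl trans, and in the absolute sense by the anion pocket, which must favour one direction of conrotation. Two selectivities are needed: ring closure must outrun direct hydride transfer to the donor-stabilised benzylic terminus C6 (the dimethoxyphenyl group slows closure), which the α-alkyl arm helps by favouring the s-trans/s-trans conformer and stabilising 12 and which slow addition of silane helps because closure is unimolecular; and hydride must go to C5, which is secondary and open, not to C1, which is fully substituted and flanked by the arm and the C7 methyl. Because no proton is lost, neither new stereocentre is erased, and the tetrasubstituted enol silane marks C1 for the next step.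

Step 7
Reactants: 13 triethyl({(3R,4S)-4-(3,4-dimethoxyphenyl)-3-methyl-2-[3-(triisopropylsilyloxy)propyl]cyclopent-1-en-1-yl}oxy)silane; 14 allyl bromide
Product: 16 (2S,3R,4S)-2-allyl-4-(3,4-dimethoxyphenyl)-3-methyl-2-[3-(triisopropylsilyloxy)propyl]cyclopentan-1-one (allyl trans to methyl, cis to aryl), via lithium enolate 15 (not isolated)
Conditions: MeLi, THF, 0 °C; then allyl bromide, DMPU, −78 → 0 °C
Reagents that add atoms: allyl bromide 14, C=CCBr; methyllithium, [Li]C (lithium kept only in 15)
Why: Methyllithium cleaves the enol Si–O bond and releases the tetrasubstituted lithium enolate regiospecifically, and SN2 allylation should occur on the face opposite the adjacent C7 methyl, as in the trans-selective alkylation of 3-substituted cyclopentanone enolates, which sets quaternary C1.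

Step 8
Reactants: 16 (2S,3R,4S)-2-allyl-4-(3,4-dimethoxyphenyl)-3-methyl-2-[3-(triisopropylsilyloxy)propyl]cyclopentan-1-one
Product: 17 (2S,3R,4S)-2-allyl-4-(3,4-dimethoxyphenyl)-2-(3-hydroxypropyl)-3-methylcyclopentan-1-one
Conditions: Bu4NF, THF, rt
Reagents that add atoms: none
Why: Fluoride-induced cleavage of the primary silyl ether, with no stereocentre at risk because C1 is quaternary and C6 and C7 are not α to the carbonyl.

Step 9
Reactants: 17 (2S,3R,4S)-2-allyl-4-(3,4-dimethoxyphenyl)-2-(3-hydroxypropyl)-3-methylcyclopentan-1-one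
Product: 18 3-[(1S,2R,3S)-1-allyl-3-(3,4-dimethoxyphenyl)-2-methyl-5-oxocyclopentyl]propanal
Conditions: Dess–Martin periodinane, CH2Cl2, 0 °C → rt
Reagents that add atoms: none
Why: Dess–Martin oxidation stops at the aldehyde (C4) and leaves the alkene, the arene and the ketone untouched.

Step 10
Reactants: 18 3-[(1S,2R,3S)-1-allyl-3-(3,4-dimethoxyphenyl)-2-methyl-5-oxocyclopentyl]propanal
Product: 19 (1S,5R,6R,7R)-1-allyl-6-(3,4-dimethoxyphenyl)-4-hydroxy-7-methylbicyclo[3.2.1]octan-8-one (C4 epimers)
Conditions: K2CO3, MeOH, 0 °C → rt, 0.01 M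
Reagents that add atoms: none
Why: Intramolecular aldol addition, 6-(enolendo)-exo-trig, known for 2-(3-oxopropyl)cyclopentanones; the ketone can enolise only toward C5, the reverse pairing would give a four-membered ring, and the tether reaches C5 only on the face where it is anchored at C1 (anti to the C6 aryl), which sets C5, while the C4 epimers converge in step 11.

Step 11
Reactants: 19 (1S,5R,6R,7R)-1-allyl-6-(3,4-dimethoxyphenyl)-4-hydroxy-7-methylbicyclo[3.2.1]octan-8-one
Product: 20 (1S,5R,6R,7R)-1-allyl-6-(3,4-dimethoxyphenyl)-7-methylbicyclo[3.2.1]octane-4,8-dione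
Conditions: Dess–Martin periodinane, CH2Cl2, rt
Reagents that add atoms: none
Why: Dess–Martin oxidation is neutral and non-nucleophilic, which matters because the β-diketone cannot enolise at bridgehead C5 (Bredt) and is therefore open to retro-Claisen cleavage by nucleophilic bases.

Step 12
Reactants: 20 (1S,5R,6R,7R)-1-allyl-6-(3,4-dimethoxyphenyl)-7-methylbicyclo[3.2.1]octane-4,8-dione
Product: 22 (1R,5S,6R,7R)-1-allyl-6-(3,4-dimethoxyphenyl)-3-hydroxy-7-methylbicyclo[3.2.1]octane-4,8-dione (C3 epimers), via potassium enolate 21 (not isolated)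
Conditions: KN(SiMe3)2, THF, −78 °C; then 2-(phenylsulfonyl)-3-phenyloxaziridine, −78 °C
Reagents that add atoms: 2-(phenylsulfonyl)-3-phenyloxaziridine, O=S(=O)(N1OC1c1ccccc1)c1ccccc1; potassium hexamethyldisilazide, [K+].C[Si](C)(C)[N-][Si](C)(C)C (potassium kept only in 21)
Why: Davis oxidation of the enolate, with C3 the only site that can give a planar enolate (C1 quaternary, C5 bridgehead) and its configuration irrelevant because it is removed in step 13.

Step 13
Reactants: 22 (1R,5S,6R,7R)-1-allyl-6-(3,4-dimethoxyphenyl)-3-hydroxy-7-methylbicyclo[3.2.1]octane-4,8-dione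
Product: 24 (1S,5S,6R,7R)-1-allyl-6-(3,4-dimethoxyphenyl)-3-hydroxy-7-methylbicyclo[3.2.1]oct-2-ene-4,8-dione (diosphenol), via 3,4,8-trione 23 (not isolated)
Conditions: Dess–Martin periodinane, CH2Cl2, rt; then Et3N (cat.)
Reagents that add atoms: none
Why: Oxidation of the acyloin gives the 1,2-diketone, which tautomerises toward C2, the only direction open to it, to the conjugated diosphenol.

Step 14
Reactants: 24 (1S,5S,6R,7R)-1-allyl-6-(3,4-dimethoxyphenyl)-3-hydroxy-7-methylbicyclo[3.2.1]oct-2-ene-4,8-dione
Product: 25 kadsurenin D, (1S,5S,6R,7R)-1-allyl-6-(3,4-dimethoxyphenyl)-3-methoxy-7-methylbicyclo[3.2.1]oct-2-ene-4,8-dione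
Conditions: Me2SO4, K2CO3 (anhydrous), acetone, rt → 50 °C
Reagents that add atoms: dimethyl sulfate, COS(=O)(=O)OC
Why: Williamson-type O-methylation of the acidic diosphenol with a hard electrophile and a non-nucleophilic carbonate base should give the enol methyl ether, and none of the four stereocentres can epimerise.

**Compound list**
1 | 5-hexyn-1-ol | C#CCCCCO | starting material
2 | (hex-5-yn-1-yloxy)triisopropylsilane | C#CCCCCO[Si](C(C)C)(C(C)C)C(C)C | intermediate
3 | 6-(triisopropylsilyloxy)hexan-2-one | CC(=O)CCCCO[Si](C(C)C)(C(C)C)C(C)C | intermediate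
4 | 3,4-dimethoxybenzaldehyde | COc1ccc(C=O)cc1OC | starting material
5 | (E)-1-(3,4-dimethoxyphenyl)-7-(triisopropylsilyloxy)hept-1-en-3-one | COc1ccc(/C=C/C(=O)CCCCO[Si](C(C)C)(C(C)C)C(C)C)cc1OC | intermediate
6 | acetaldehyde | CC=O | starting material
7 | lithium enolate of 5 at the α′-methylene (not isolated) | COc1ccc(/C=C/C([O-])=CCCCO[Si](C(C)C)(C(C)C)C(C)C)cc1OC.[Li+] | intermediate
8 | (E)-1-(3,4-dimethoxyphenyl)-4-(1-hydroxyethyl)-7-(triisopropylsilyloxy)hept-1-en-3-one, diastereomer mixture | COc1ccc(/C=C/C(=O)C(CCCO[Si](C(C)C)(C(C)C)C(C)C)C(C)O)cc1OC | intermediate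
9 | methanesulfonate of 8 (not isolated) | COc1ccc(/C=C/C(=O)C(CCCO[Si](C(C)C)(C(C)C)C(C)C)C(C)OS(C)(=O)=O)cc1OC | intermediate
10 | (1E,4E)-1-(3,4-dimethoxyphenyl)-4-[3-(triisopropylsilyloxy)propyl]hexa-1,4-dien-3-one | C/C=C(\CCCO[Si](C(C)C)(C(C)C)C(C)C)C(=O)/C=C/c1ccc(OC)c(OC)c1 | intermediate
11 | triethylsilane | CC[SiH](CC)CC | starting material
12 | 2-(triethylsilyloxy)allyl cation C1–C8–C5 of the closed ring, drawn with the charge at C5 (not isolated) | CC[Si](CC)(CC)OC1=C(CCCO[Si](C(C)C)(C(C)C)C(C)C)[C@H](C)[C@@H](c2ccc(OC)c(OC)c2)[CH+]1 | intermediate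
13 | triethyl({(3R,4S)-4-(3,4-dimethoxyphenyl)-3-methyl-2-[3-(triisopropylsilyloxy)propyl]cyclopent-1-en-1-yl}oxy)silane | CC[Si](CC)(CC)OC1=C(CCCO[Si](C(C)C)(C(C)C)C(C)C)[C@H](C)[C@@H](c2ccc(OC)c(OC)c2)C1 | intermediate
14 | allyl bromide | C=CCBr | starting material
15 | lithium (3R,4S)-4-(3,4-dimethoxyphenyl)-3-methyl-2-[3-(triisopropylsilyloxy)propyl]cyclopent-1-en-1-olate (not isolated) | [Li+].[O-]C1=C(CCCO[Si](C(C)C)(C(C)C)C(C)C)[C@H](C)[C@@H](c2ccc(OC)c(OC)c2)C1 | intermediate
16 | (2S,3R,4S)-2-allyl-4-(3,4-dimethoxyphenyl)-3-methyl-2-[3-(triisopropylsilyloxy)propyl]cyclopentan-1-one | C=CC[C@]1(CCCO[Si](C(C)C)(C(C)C)C(C)C)C(=O)C[C@H](c2ccc(OC)c(OC)c2)[C@H]1C | intermediate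
17 | (2S,3R,4S)-2-allyl-4-(3,4-dimethoxyphenyl)-2-(3-hydroxypropyl)-3-methylcyclopentan-1-one | C=CC[C@]1(CCCO)C(=O)C[C@H](c2ccc(OC)c(OC)c2)[C@H]1C | intermediate
18 | 3-[(1S,2R,3S)-1-allyl-3-(3,4-dimethoxyphenyl)-2-methyl-5-oxocyclopentyl]propanal | C=CC[C@]1(CCC=O)C(=O)C[C@H](c2ccc(OC)c(OC)c2)[C@H]1C | intermediate
19 | (1S,5R,6R,7R)-1-allyl-6-(3,4-dimethoxyphenyl)-4-hydroxy-7-methylbicyclo[3.2.1]octan-8-one, C4 epimers | C=CC[C@]12CCC(O)[C@H](C1=O)[C@H](c1ccc(OC)c(OC)c1)[C@H]2C | intermediate
20 | (1S,5R,6R,7R)-1-allyl-6-(3,4-dimethoxyphenyl)-7-methylbicyclo[3.2.1]octane-4,8-dione | C=CC[C@]12CCC(=O)[C@H](C1=O)[C@H](c1ccc(OC)c(OC)c1)[C@H]2C | intermediate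
21 | potassium C3=C4 enolate of 20 (not isolated) | C=CC[C@]12CC=C([O-])[C@H](C1=O)[C@H](c1ccc(OC)c(OC)c1)[C@H]2C.[K+] | intermediate
22 | (1R,5S,6R,7R)-1-allyl-6-(3,4-dimethoxyphenyl)-3-hydroxy-7-methylbicyclo[3.2.1]octane-4,8-dione, C3 epimers | C=CC[C@]12CC(O)C(=O)[C@H](C1=O)[C@H](c1ccc(OC)c(OC)c1)[C@H]2C | intermediate
23 | (1R,5S,6R,7R)-1-allyl-6-(3,4-dimethoxyphenyl)-7-methylbicyclo[3.2.1]octane-3,4,8-trione (not isolated) | C=CC[C@]12CC(=O)C(=O)[C@H](C1=O)[C@H](c1ccc(OC)c(OC)c1)[C@H]2C | intermediate
24 | (1S,5S,6R,7R)-1-allyl-6-(3,4-dimethoxyphenyl)-3-hydroxy-7-methylbicyclo[3.2.1]oct-2-ene-4,8-dione | C=CC[C@]12C=C(O)C(=O)[C@H](C1=O)[C@H](c1ccc(OC)c(OC)c1)[C@H]2C | intermediate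
25 | kadsurenin D, (1S,5S,6R,7R)-1-allyl-6-(3,4-dimethoxyphenyl)-3-methoxy-7-methylbicyclo[3.2.1]oct-2-ene-4,8-dione | C=CC[C@]12C=C(OC)C(=O)[C@H](C1=O)[C@H](c1ccc(OC)c(OC)c1)[C@H]2C | target

**Totals**
Total step count: 14.
Longest linear sequence: 14 steps (1 → 25).

**Steps most likely to fail**

Step 6. Several things may go wrong:
- The silane may transfer hydride to the activated, donor-stabilised dienone before the ring closes.
- Hydride may arrive at C1 instead of C5.
- Proton loss may outrun hydride capture.
- The ion pair may discriminate too weakly between the two senses of conrotation.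

The fallback sets out from 10 and comes back at 15, and divides the event into two established operations. Run without silane, the confined-acid-catalysed enantioselective Nazarov cyclisation should end by loss of the C7 proton. With the acid of the appropriate hand, it should give (4R)-4-(3,4-dimethoxyphenyl)-3-methyl-2-[3-(triisopropylsilyloxy)propyl]cyclopent-2-en-1-one F1, in which C6 is retained. Dissolving-metal reduction of this enone (Li, NH3/THF, t-BuOH 1 equiv, −78 °C) should protonate C7 into the more stable trans arrangement. It should also leave lithium enolate 15 regiospecifically across C1–C8, which is allylated as in step 7 (reductive alkylation).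

Step 7. Facial selectivity at the tetrasubstituted enolate may be poor. Proton exchange between enolate and product may erode the regiochemical integrity. A second allylation at C5 may also occur. The fallback sets out from 13 and comes back at 16, and replaces substrate-controlled SN2 alkylation by catalyst-controlled allyl transfer. The enolate released with MeLi is O-acylated with allyl chloroformate to give allyl (3R,4S)-4-(3,4-dimethoxyphenyl)-3-methyl-2-[3-(triisopropylsilyloxy)propyl]cyclopent-1-en-1-yl carbonate F2. Zerovalent palladium (Pd2(dba)3 with the t-Bu-PHOX antipode that reinforces the substrate bias, toluene, rt) then effects the Tsuji-type decarboxylative allylation. The enolate is formed and consumed at the metal, so it cannot equilibrate, and the ligand adds its own facial preference.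

Step 10. The aldol/retro-aldol equilibrium may be unfavourable, or the aldehyde may condense intermolecularly. The fallback sets out from 16 and comes back at 19, and generates the C5 nucleophile reductively instead of by equilibrium deprotonation.
- Ketone 16 is converted (LiN(SiMe3)2, Me3SiCl, THF, −78 °C) into the C5=C8 trimethylsilyl enol ether F3.
- NBS at −78 °C gives the C5 bromo ketone F4.
- HF·pyridine frees the bromo alcohol F5.
- Dess–Martin oxidation gives the bromo aldehyde F6.
- SmI2 (2.2 equiv, THF, −78 °C) produces the trivalent samarium enolate, which closes onto the aldehyde in an intramolecular Reformatsky-type reaction.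

The chelated samarium aldolate should not revert, and protonation gives 19.

**Further compounds**
F1 | step 6 | (4R)-4-(3,4-dimethoxyphenyl)-3-methyl-2-[3-(triisopropylsilyloxy)propyl]cyclopent-2-en-1-one | CC1=C(CCCO[Si](C(C)C)(C(C)C)C(C)C)C(=O)C[C@@H]1c2ccc(OC)c(OC)c2
F2 | step 7 | allyl (3R,4S)-4-(3,4-dimethoxyphenyl)-3-methyl-2-[3-(triisopropylsilyloxy)propyl]cyclopent-1-en-1-yl carbonate | C=CCOC(=O)OC1=C(CCCO[Si](C(C)C)(C(C)C)C(C)C)[C@H](C)[C@@H](c2ccc(OC)c(OC)c2)C1
F3 | step 10 | C5=C8 trimethylsilyl enol ether of 16, C1, C6 and C7 as in 16 | C=CC[C@]1(CCCO[Si](C(C)C)(C(C)C)C(C)C)C(O[Si](C)(C)C)=C[C@H](c2ccc(OC)c(OC)c2)[C@H]1C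
F4 | step 10 | C5 bromo derivative of 16 (C5 epimers), C1, C6 and C7 as in 16 | C=CC[C@]1(CCCO[Si](C(C)C)(C(C)C)C(C)C)C(=O)C(Br)[C@H](c2ccc(OC)c(OC)c2)[C@H]1C
F5 | step 10 | C5 bromo derivative of 17 (C5 epimers) | C=CC[C@]1(CCCO)C(=O)C(Br)[C@H](c2ccc(OC)c(OC)c2)[C@H]1C
F6 | step 10 | C5 bromo derivative of 18 (C5 epimers) | C=CC[C@]1(CCC=O)C(=O)C(Br)[C@H](c2ccc(OC)c(OC)c2)[C@H]1C
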